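## Retrosynthetic overview

1. C4–OH comes last, by cis-selective 1,2-reduction of the C4 ketone of the bicyclic dione, under substrate control from C2.
2. Ring C is formed second, by a two-atom ring expansion of (S)-4-phenyloxetan-2-one. The enol C4a=C8a of ring A is inserted into the acyl C–O bond (C4–C4a first, then O1–C8a). The C2–O1 bond is never broken.
3. The β-lactone comes from benzaldehyde and ketene (from acetyl chloride) by catalytic asymmetric cyclocondensation, which sets C2.
4. Ring A is formed first, by a [5+1] double Claisen condensation of 3,3-diprenylpentane-2,4-dione with dimethyl carbonate. The methyl enol ether is then placed at the one unhindered carbonyl (C5).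
5. The quaternary C8 comes from double C-prenylation of acetylacetone.

Positions follow flavan numbering (O1, C2 … C8a). Prenyl = 3-methylbut-2-en-1-yl.

Assumption: O-trimethylsilylquinidine is taken to give the (S)-lactone. If the sense proves opposite, its pseudoenantiomer O-trimethylsilylquinine is used.

## Route

Step 1
Reactants: 1 pentane-2,4-dione (acetylacetone); 2 1-bromo-3-methylbut-2-ene (prenyl bromide, 2.3 equiv)
Product: 3 3,3-bis(3-methylbut-2-en-1-yl)pentane-2,4-dione
Conditions: K2CO3 (3 equiv), dry acetone, reflux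
Reagents that add atoms: none
Why: Double C-alkylation of the 1,3-diketone enolate (SN2 on a soft allylic bromide) ends at the quaternary carbon because no acidic central hydrogen is left; no stereocentre is formed.

Step 2
Reactants: 3 3,3-bis(3-methylbut-2-en-1-yl)pentane-2,4-dione; 4 dimethyl carbonate
Product: 6 5-methoxy-2,2-bis(3-methylbut-2-en-1-yl)cyclohex-4-ene-1,3-dione, via trione 5 (not isolated)
Conditions: NaN(SiMe3)2 (4.2 equiv), THF, −78 °C; 4 (1.05 equiv), −78 → 55 °C; then 0 °C, HCl in MeOH (to pH 1–2), 23 °C, 3 h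
Reagents that add atoms: methanol, CO
Why: A [5+1] double Claisen condensation (carbomethoxylation of the bis-enolate, then Dieckmann closure) is driven by the stabilised trionate, and the acid-catalysed enol etherification (vinylogous Fischer esterification) goes to the only carbonyl not flanked by the quaternary carbon, as with 4,4-dialkylcyclohexane-1,3-diones; no stereocentre is formed.

Step 3
Reactants: 7 benzaldehyde; 8 acetyl chloride (slow addition)
Product: 10 (S)-4-phenyloxetan-2-one, via ketene 9 (not isolated)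
Conditions: i-Pr2NEt (2.5 equiv), O-trimethylsilylquinidine (10 mol %), LiClO4, CH2Cl2/Et2O, −78 °C
Reagents that add atoms: none
Why: In this alkaloid/lithium co-catalysed acyl halide–aldehyde cyclocondensation (Wynberg-type formal [2+2], stepwise aldol then lactonisation), the chiral ammonium enolate of ketene adds to one face of lithium-activated benzaldehyde and sets the (S) centre that becomes C2.

Step 4
Reactants: 6 5-methoxy-2,2-bis(3-methylbut-2-en-1-yl)cyclohex-4-ene-1,3-dione; 10 (S)-4-phenyloxetan-2-one (1.1 equiv, slow addition)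
Product: 13 (2S)-5-methoxy-8,8-bis(3-methylbut-2-en-1-yl)-2-phenyl-2,3-dihydro-4H-chromene-4,7(8H)-dione, via hydroxy triketone 11 (not isolated), via pyridinium enol ether 12 (not isolated)
Conditions: DMAP (0.3 equiv), i-Pr2NEt (1.1 equiv), MeCN, 40 °C; then 0 °C, 2-bromo-1-ethylpyridinium tetrafluoroborate (1.2 equiv), i-Pr2NEt (1.2 equiv), 0 → 23 °C, short contact time
Reagents that add atoms: none
Why: Proposed new method: formal insertion of an enol C=C into the acyl C–O bond of a β-lactone (oxetan-2-one to 2,3-dihydropyran-4-one, four- to six-membered ring expansion); DMAP opens the strained lactone at the acyl carbon and passes the acyl group to carbon of the enolate of 6, whose two nucleophilic carbons are equivalent, so only the chelated triketone 11 can form, and 11, being about as acidic as a carboxylic acid, is the thermodynamic sink and as its anion is shielded from retro-aldol cleavage and dehydration; the 2-halopyridinium salt then reacts with this triketonate rather than with the neutral alcohol to give 12, in which C8a carries by far the best leaving group on the ring (1-ethyl-2-pyridone against methoxide at C5), and the benzylic hydroxyl closes ring C by addition–elimination at C8a; the C2–O1 bond is never broken, so the (S) centre of 10 is kept; the closest known reaction types are the DMAP-mediated C-acylation of cyclic 1,3-diones, the Claisen-type acyl opening of β-lactones by enolates and the Mukaiyama lactonisation of hydroxy acids, used here in vinylogous form.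

Step 5
Reactants: 13 (2S)-5-methoxy-8,8-bis(3-methylbut-2-en-1-yl)-2-phenyl-2,3-dihydro-4H-chromene-4,7(8H)-dione
Product: 14 pongaflavanol, (2S,4S)-4-hydroxy-5-methoxy-8,8-bis(3-methylbut-2-en-1-yl)-2-phenyl-3,4-dihydro-2H-chromen-7(8H)-one
Conditions: NaBH4 (1.0 equiv), CeCl3·7H2O (1.1 equiv), MeOH/THF, −78 → −40 °C; pH 7 buffer work-up
Reagents that add atoms: none
Why: In this Luche 1,2-reduction the C7 carbonyl is shielded by the neighbouring quaternary carbon and deactivated by two vinylogous oxygen donors, so hydride goes to C4, axially on the half-chair with equatorial 2-phenyl, giving the pseudo-equatorial 2,4-cis alcohol (4S), as with flavanones.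

## Compound list

1 | pentane-2,4-dione | CC(=O)CC(C)=O | starting material
2 | 1-bromo-3-methylbut-2-ene | CC(C)=CCBr | starting material
3 | 3,3-bis(3-methylbut-2-en-1-yl)pentane-2,4-dione | CC(=O)C(CC=C(C)C)(CC=C(C)C)C(C)=O | intermediate
4 | dimethyl carbonate | COC(=O)OC | starting material
5 | 2,2-bis(3-methylbut-2-en-1-yl)cyclohexane-1,3,5-trione | O=C1CC(=O)C(CC=C(C)C)(CC=C(C)C)C(=O)C1 | intermediate
6 | 5-methoxy-2,2-bis(3-methylbut-2-en-1-yl)cyclohex-4-ene-1,3-dione | COC1=CC(=O)C(CC=C(C)C)(CC=C(C)C)C(=O)C1 | intermediate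
7 | benzaldehyde | O=Cc1ccccc1 | starting material
8 | acetyl chloride | CC(=O)Cl | starting material
9 | ketene | C=C=O | intermediate
10 | (S)-4-phenyloxetan-2-one | O=C1C[C@@H](c2ccccc2)O1 | intermediate
11 | 5-hydroxy-4-[(3S)-3-hydroxy-3-phenylpropanoyl]-3-methoxy-6,6-bis(3-methylbut-2-en-1-yl)cyclohexa-2,4-dien-1-one | COC1=CC(=O)C(CC=C(C)C)(CC=C(C)C)C(O)=C1C(=O)C[C@H](O)c1ccccc1 | intermediate
12 | 1-ethyl-2-{[2-((3S)-3-hydroxy-3-phenylpropanoyl)-3-methoxy-5-oxo-6,6-bis(3-methylbut-2-en-1-yl)cyclohexa-1,3-dien-1-yl]oxy}pyridinium tetrafluoroborate | COC1=CC(=O)C(CC=C(C)C)(CC=C(C)C)C(Oc2cccc[n+]2CC)=C1C(=O)C[C@H](O)c1ccccc1.F[B-](F)(F)F | intermediate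
13 | (2S)-5-methoxy-8,8-bis(3-methylbut-2-en-1-yl)-2-phenyl-2,3-dihydro-4H-chromene-4,7(8H)-dione | COC1=CC(=O)C(CC=C(C)C)(CC=C(C)C)C2=C1C(=O)C[C@@H](c1ccccc1)O2 | intermediate
14 | pongaflavanol, (2S,4S)-4-hydroxy-5-methoxy-8,8-bis(3-methylbut-2-en-1-yl)-2-phenyl-3,4-dihydro-2H-chromen-7(8H)-one | COC1=CC(=O)C(CC=C(C)C)(CC=C(C)C)C2=C1[C@@H](O)C[C@@H](c1ccccc1)O2 | target

## Step count and risks

Total step count: 5. Longest linear sequence: 4 (steps 1, 2, 4, 5).

**Most likely to fail, first: step 4, the proposed ring expansion.**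
- The stabilised enolate of 6 may attack the benzylic carbon of 10 (alkyl C–O cleavage), or 10 may oligomerise.
- The pyridinium salt may activate the side-chain oxygen of 11 instead of the ring oxygen.
- The hydroxyl may displace the C5 methoxy group instead of closing at C8a.
- Amine base may racemise 13 by retro-oxa-Michael opening.

The fallback uses known chemistry only. It sets out from 6 and 7 and comes back to the route at 14.
- C-acetylation of 6 (Ac2O, Et3N, DMAP, CH2Cl2, with O-to-C acyl transfer) gives 4-acetyl-5-hydroxy-3-methoxy-6,6-bis(3-methylbut-2-en-1-yl)cyclohexa-2,4-dien-1-one F4.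
- Claisen–Schmidt condensation with 7 (KOH, EtOH) gives the chalcone analogue 5-hydroxy-3-methoxy-6,6-bis(3-methylbut-2-en-1-yl)-4-[(E)-3-phenylprop-2-enoyl]cyclohexa-2,4-dien-1-one F5.
- Oxa-Michael closure through the only free enol oxygen (NaOAc, EtOH, reflux) gives racemic 5-methoxy-8,8-bis(3-methylbut-2-en-1-yl)-2-phenyl-2,3-dihydro-4H-chromene-4,7(8H)-dione F6.
- Kinetic resolution by asymmetric transfer hydrogenation (RuCl[(S,S)-TsDPEN](p-cymene), HCO2H/Et3N), as practised on racemic flavanones, reduces the (2S) enantiomer to 14. It leaves the unreacted (2R)-5-methoxy-8,8-bis(3-methylbut-2-en-1-yl)-2-phenyl-2,3-dihydro-4H-chromene-4,7(8H)-dione F7, which is separated.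

**Second: step 2.**
- Dimethyl carbonate is a weak electrophile.
- The second enolate may be carbomethoxylated instead of closing the ring.
- Methoxide may cleave any non-enolised 2,2-disubstituted 1,3-diketone by retro-Claisen reaction.
- The acid stage may give some of the hindered enol ether or cyclise an enol onto a prenyl group.

The fallback changes the ring disconnection from [5+1] to [4+2]. It sets out from 2 and comes back at 5.
- Methyl acetoacetate F1 is dialkylated with 2 (K2CO3, acetone, reflux) to methyl 2-acetyl-5-methyl-2-(3-methylbut-2-en-1-yl)hex-4-enoate F2.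
- The kinetic enolate of F2 (LiN(i-Pr)2, THF, −78 °C) is acetylated with N-methoxy-N-methylacetamide to methyl 2,2-bis(3-methylbut-2-en-1-yl)-3,5-dioxohexanoate F3.
- The 1,3-diketone dianion (LiN(i-Pr)2, 2.2 equiv) attacks the ester through its terminal carbon (Dieckmann closure) to give 5. This is isolated and etherified with HCl/MeOH as in step 2.

**Third: step 5.**
- The C4 carbonyl is itself a vinylogous ester and may react slowly.
- C7 may compete with C4 for hydride.
- The ionisable allylic alcohol 14 may be solvolysed to its methyl ether by the cerium salt in methanol.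

The fallback avoids protic and Lewis acidic media and delivers the alcohol in protected form. It sets out from 13 and comes back at 14.
- Copper hydride catalysed 1,2-hydrosilylation ([(Ph3P)CuH]6 cat., PhMe2SiH, toluene, 0 °C) gives (2S,4S)-4-{[dimethyl(phenyl)silyl]oxy}-5-methoxy-8,8-bis(3-methylbut-2-en-1-yl)-2-phenyl-3,4-dihydro-2H-chromen-7(8H)-one F8.
- F8 is purified and cleaved with Bu4NF/AcOH in THF to 14.

## Further compounds

F1 | step 2 | methyl acetoacetate (purchased) | COC(=O)CC(C)=O
F2 | step 2 | methyl 2-acetyl-5-methyl-2-(3-methylbut-2-en-1-yl)hex-4-enoate | COC(=O)C(CC=C(C)C)(CC=C(C)C)C(C)=O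
F3 | step 2 | methyl 2,2-bis(3-methylbut-2-en-1-yl)-3,5-dioxohexanoate | COC(=O)C(CC=C(C)C)(CC=C(C)C)C(=O)CC(C)=O
F4 | step 4 | 4-acetyl-5-hydroxy-3-methoxy-6,6-bis(3-methylbut-2-en-1-yl)cyclohexa-2,4-dien-1-one | COC1=CC(=O)C(CC=C(C)C)(CC=C(C)C)C(O)=C1C(C)=O
F5 | step 4 | 5-hydroxy-3-methoxy-6,6-bis(3-methylbut-2-en-1-yl)-4-[(E)-3-phenylprop-2-enoyl]cyclohexa-2,4-dien-1-one | COC1=CC(=O)C(CC=C(C)C)(CC=C(C)C)C(O)=C1C(=O)/C=C/c1ccccc1
F6 | step 4 | racemic 5-methoxy-8,8-bis(3-methylbut-2-en-1-yl)-2-phenyl-2,3-dihydro-4H-chromene-4,7(8H)-dione | COC1=CC(=O)C(CC=C(C)C)(CC=C(C)C)C2=C1C(=O)CC(c1ccccc1)O2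
F7 | step 4 | (2R)-5-methoxy-8,8-bis(3-methylbut-2-en-1-yl)-2-phenyl-2,3-dihydro-4H-chromene-4,7(8H)-dione | COC1=CC(=O)C(CC=C(C)C)(CC=C(C)C)C2=C1C(=O)C[C@H](c1ccccc1)O2
F8 | step 5 | (2S,4S)-4-{[dimethyl(phenyl)silyl]oxy}-5-methoxy-8,8-bis(3-methylbut-2-en-1-yl)-2-phenyl-3,4-dihydro-2H-chromen-7(8H)-one | COC1=CC(=O)C(CC=C(C)C)(CC=C(C)C)C2=C1[C@@H](O[Si](C)(C)c1ccccc1)C[C@@H](c1ccccc1)O2
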